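The runs were generated by integration from invented constants, and the scatter is random.

At one constant temperature, the meeting had 4 stirred flasks, followed for 7.4 min each, in which catalyst turns starting material into target, and it had to reckon a fifth, Thursday's.

| flask | starting material | catalyst | time |
|---|---|---|---|
| Saturday's | 0.0500 M | 0.00100 M |  |
| Monday's | 0.0250 M | 0.00100 M |  |
| Friday's | 0.100 M | 0.00100 M |  |
| Sunday's | 0.0500 M | 0.00150 M |  |
| Thursday's | 0.150 M | 5.00 × 10⁻⁴ M | 7.4 min |

| run | time / min | [target] / M |
|---|---|---|
| Saturday's run | 0.27 | 0.0023 |
| Saturday's run | 0.81 | 0.0053 |
| Saturday's run | 1.5 | 0.0101 |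
| Saturday's run | 2.4 | 0.0130 |
| Saturday's run | 3.5 | 0.0171 |
| Saturday's run | 4.7 | 0.0189 |
| Saturday's run | 6.0 | 0.0215 |
| Saturday's run | 7.4 | 0.0224 |
| Monday's run | 0.27 | 9 × 10⁻⁴ |
| Monday's run | 0.81 | 0.0025 |
| Monday's run | 1.5 | 0.0047 |
| Monday's run | 2.4 | 0.0062 |
| Monday's run | 3.5 | 0.0080 |
| Monday's run | 4.7 | 0.0101 |
| Monday's run | 6.0 | 0.0104 |
| Monday's run | 7.4 | 0.0114 |
| Friday's run | 0.27 | 0.0034 |
| Friday's run | 0.81 | 0.0107 |
| Friday's run | 1.5 | 0.0172 |
| Friday's run | 2.4 | 0.0257 |
| Friday's run | 3.5 | 0.0338 |
| Friday's run | 4.7 | 0.0390 |
| Friday's run | 6.0 | 0.0428 |
| Friday's run | 7.4 | 0.0453 |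
| Sunday's run | 0.27 | 0.0036 |
| Sunday's run | 0.81 | 0.0073 |
| Sunday's run | 1.5 | 0.0130 |
| Sunday's run | 2.4 | 0.0183 |
| Sunday's run | 3.5 | 0.0219 |
| Sunday's run | 4.7 | 0.0241 |
| Sunday's run | 6.0 | 0.0266 |
| Sunday's run | 7.4 | 0.0264 |

(each reading ± 5 × 10⁻⁴ M)

- Overall: starting material -> target, with catalyst as catalyst.
- Constant volume, constant temperature.
- An order is taken over about fifteen percent of the charge, up and down.

- how the opening rate goes with [catalyst] round the charge of the Saturday's run: the exponent of the rate at two percent of starting material gone to target
- how the opening rate goes with [starting material] round the charge of the Saturday's run: the exponent of the rate at two percent of starting material gone to target (one fixed amount of target, the same in the runs compared)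
- target in the Thursday's run at 7.4 min, as a share of the starting material charged
- which of these the readings show (the catalyst dies in pairs / the product decays / the substrate ties up the catalyst / an uncatalysed path runs beside / the product ties up the catalyst)

The chair proposed to judge every flask by one time. Saturday's reading at 0.81 min gave a conversion clock of 7.64 min, the charge of starting material over the target made per minute up to that reading, the field's pseudo-first-order time. The chair reported clocks of 7.57 min for Friday's flask and 8.10 min for Monday's, and read an order in starting material of 1.01 from Friday's flask against Saturday's, at one time rather than one amount of target. Sunday's clock was 5.55 min, which gives an order in catalyst of 0.790; the chair took this as first order within the scatter of such small readings. Thursday's catalyst is half of Saturday's, so the chair set Thursday's clock at 15.3 min, although Thursday's charge of starting material lies beyond the simulated ones.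

The second member objected that the clock alone puts Saturday's flask at 62.0 % by 7.4 min, while the reading is 44.8 %. Sunday's last readings stand flat at 0.0266 M and 0.0264 M, with 0.0132 M of starting material left by Sunday's clock. The member therefore argued that target goes as fast as it forms there, with a lifetime of 11.1 min. The chair committed to decay of target and gave Thursday 27.3 %, lower than the 38.3 % of the clock alone.

The forecast gave orders of 1 in catalyst and 1.07 in starting material, 33.5 % for Thursday and "the catalyst dies in pairs", on the ground that “The stall near 45–50% with substrate left means the catalyst is dying.” Its share is more than the chair's by 6.2 percentage points.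

Thursday's flask gave 28.8 % of its charge as target at 7.4 min; round Saturday's charge the orders are 1.0 in catalyst and 1.0 in starting material, and the readings show that the product decays.

    catalyst + starting material → target + catalyst (142.2 M⁻¹ min⁻¹)
    target → decomposed product (0.09180 min⁻¹)

Sunday's rate stood at 1.5 times Saturday's where the same amount of target had been made. Saturday's clock divided by that ratio is 5.07 min for Sunday's flask, and with the target's lifetime of 10.9 min from the second step it gives 51.4 % of Sunday's charge as target at 7.4 min, against a reading of 52.8 %.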